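**Assumption:** ring carbons are numbered as they appear in the target SMILES (C1 and C4 carry the aminoimidazoles, C2 the pyrrole arm, C3 the bromopyrrole arm), which makes the target all-trans (1S,2R,3R,4S). The product is isolated as its bis-HCl salt; SMILES are given as free bases.

## Retrosynthetic overview

1. Both 2-aminoimidazoles are formed last, together, from a bis(α-aminoketone) and cyanamide. The two different pyrrole amides come from stepwise acylation of a C2-symmetric diamine, whose two amines are homotopic.
2. The all-trans core comes from a cis-anti-cis precursor by epimerising only the two ketone-bearing ring carbons (C1, C4). The CH2N-bearing carbons (C2, C3) cannot enolise and hold the stereochemical information.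
3. The CH2NH2 arms come from lactone carbonyls (ammonolysis, then amide reduction). The ketones come from the lactone carbinol carbons.
4. Key disconnection: the cyclobutane comes from a head-to-head [2+2] photodimerisation of an (S)-5-(aminomethyl)butenolide made from (S)-5-(hydroxymethyl)furan-2(5H)-one. C5 directs both new bonds to the anti face and later becomes imidazole C4.
5. Ring order: cyclobutane first (flanked by two temporary γ-lactones), the two imidazoles last; the pyrroles are bought.

## Route

**Step 1**
Reactants: 1, (S)-5-(hydroxymethyl)furan-2(5H)-one; 2, ethyl N-Boc-oxamate.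
Product: 3, ethyl 2-[(tert-butoxycarbonyl){[(2S)-5-oxo-2,5-dihydrofuran-2-yl]methyl}amino]-2-oxoacetate.
Conditions: PPh3, DIAD, THF, 0 °C → rt.
Reagents that add atoms: ethyl N-Boc-oxamate, CCOC(=O)C(=O)NC(=O)OC(C)(C)C.
Why: Mitsunobu N-alkylation of the acidic imide N–H at the primary carbinol; C5 is not involved and stays (S).

**Step 2**
Reactants: 3 (two molecules).
Product: 4, (1S,2S,5S,6S,7S,8S)-5,8-bis{[N-Boc-N-(ethoxyoxalyl)amino]methyl}-4,9-dioxatricyclo[5.3.0.0^2,6]decane-3,10-dione, the C2-symmetric head-to-head, cis-anti-cis cyclobutane bis-γ-lactone.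
Conditions: hν (medium-pressure Hg lamp, Pyrex, λ > 290 nm), degassed acetone (solvent and triplet sensitiser, ~0.4 M), 0 °C; chromatography, recovered 3 recycled.
Reagents that add atoms: none.
Why: Triplet-sensitised butenolide [2+2] photodimerisation in which each lactone is attacked anti to its C5 substituent; two (S)-lactones both reacting on their anti faces can only unite head-to-head/anti (or the congested head-to-tail/syn), so the four ring stereocentres are set by C5, with the lactone α-carbons (future C2, C3) already in their final configuration.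

**Step 3**
Reactants: 4; 5, ammonia.
Product: 6, (1S,2S,3S,4S)-3,4-bis[(1S)-2-(Boc-amino)-1-hydroxyethyl]cyclobutane-1,2-dicarboxamide (each carboxamide cis to its neighbouring side chain, the two carboxamides trans).
Conditions: 7 M NH3 in MeOH, 0 °C → rt; concentrate cold and use directly.
Reagents that add atoms: ammonia, N.
Why: Ammonolysis of the strained cis-fused γ-lactones gives γ-hydroxy primary amides while the far more electrophilic N-oxalyl group is cleaved (leaving NHBoc); no stereocentre is touched under these weakly basic conditions.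

**Step 4**
Reactants: 6.
Product: 7, di-tert-butyl {[(1R,2R,3R,4R)-3,4-bis(aminomethyl)cyclobutane-1,2-diyl]bis[(2S)-2-hydroxyethane-2,1-diyl]}biscarbamate (C2-symmetric diamine; same geometry as 6, descriptors change only through CIP priorities).
Conditions: BH3·THF (excess), THF, 0 → 65 °C; MeOH quench, then MeOH reflux to break the amine–boranes.
Reagents that add atoms: none.
Why: Electrophilic borane reduces primary amides to amines much faster than carbamates and only borylates the carbinols; no stereocentre is touched.

**Step 5**
Reactants: 7; 8, 4-bromo-2-(trichloroacetyl)pyrrole.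
Product: 9, the mono-(4-bromopyrrole-2-carboxamide) of 7 (one CH2NH2 arm left free).
Conditions: 8 (0.9 equiv, slow addition), i-Pr2NEt, MeCN/DMF, 0 °C → rt; unreacted 7 recovered and recycled.
Reagents that add atoms: 4-bromo-2-(trichloroacetyl)pyrrole, O=C(c1cc(Br)c[nH]1)C(Cl)(Cl)Cl.
Why: Haloform-type acyl transfer from the trichloromethyl ketone is selective for amine over hydroxyl, and because the two amines of 7 are homotopic the statistical mono-acylation gives a single compound.

**Step 6**
Reactants: 9; 10, 2-(trichloroacetyl)pyrrole.
Product: 11, the mixed bis-amide diol: cyclobutane (1R,2R,3R,4R) with C2 = CH2NHCO-(pyrrol-2-yl), C3 = CH2NHCO-(4-bromopyrrol-2-yl), C1 and C4 = (1S)-2-(Boc-amino)-1-hydroxyethyl.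
Conditions: 10 (1.3 equiv), i-Pr2NEt, DMF, rt.
Reagents that add atoms: 2-(trichloroacetyl)pyrrole, O=C(c1ccc[nH]1)C(Cl)(Cl)Cl.
Why: The same haloform-type N-acylation on the remaining primary amine; alcohols, carbamates and pyrrole N–H do not react.

**Step 7**
Reactants: 11.
Product: 12, the bis(α-Boc-aminoketone), cyclobutane (1R,2R,3R,4R): C1 and C4 = C(=O)CH2NHBoc, each still cis to its neighbouring CH2N arm and trans to each other.
Conditions: Dess–Martin periodinane, NaHCO3, CH2Cl2, 0 °C → rt.
Reagents that add atoms: none.
Why: Buffered Dess–Martin oxidation converts the two secondary carbinols to ketones without affecting acylpyrroles, amides or carbamates; the bought stereocentres are erased here after having set the ring.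

**Step 8**
Reactants: 12.
Product: 13, the all-trans bis(α-Boc-aminoketone), cyclobutane (1S,2R,3R,4S).
Conditions: DBU (0.5–1 equiv), CH2Cl2, 0 °C → rt.
Reagents that add atoms: none.
Why: Base-mediated thermodynamic epimerisation α to the ketones inverts C1 and C4 from cis to trans relative to their CH2N neighbours; C2 and C3 cannot enolise, so the all-trans product forms without racemisation.

**Step 9**
Reactants: 13; 14, cyanamide.
Product: 15, desbromosceptrin (as bis-HCl salt), all-trans (1S,2R,3R,4S).
Conditions: 4 M HCl in dioxane/MeOH, rt, evaporate; then H2NCN (10 equiv), H2O, pH ≈ 4.5, 95 °C.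
Reagents that add atoms: cyanamide, N#CN.
Why: Boc removal gives the bis(α-aminoketone) salt, which undergoes the Marckwald/Lancini-type condensation with cyanamide (guanidine formation, then cyclodehydration) to both 2-aminoimidazoles; once aromatised, C1 and C4 can no longer epimerise.

## Compound list

1 | (S)-5-(hydroxymethyl)furan-2(5H)-one | O=C1C=C[C@@H](CO)O1 | starting material
2 | ethyl N-Boc-oxamate | CCOC(=O)C(=O)NC(=O)OC(C)(C)C | starting material
3 | ethyl 2-[(Boc){[(2S)-5-oxo-2,5-dihydrofuran-2-yl]methyl}amino]-2-oxoacetate | CCOC(=O)C(=O)N(C[C@@H]1C=CC(=O)O1)C(=O)OC(C)(C)C | intermediate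
4 | C2-symmetric head-to-head cis-anti-cis cyclobutane bis-γ-lactone (all six centres S) | O=C1O[C@H](CN(C(=O)OC(C)(C)C)C(=O)C(=O)OCC)[C@@H]2[C@H]1[C@H]3C(=O)O[C@H](CN(C(=O)OC(C)(C)C)C(=O)C(=O)OCC)[C@@H]23 | intermediate
5 | ammonia | N | starting material
6 | (1S,2S,3S,4S)-3,4-bis[(1S)-2-(Boc-amino)-1-hydroxyethyl]cyclobutane-1,2-dicarboxamide | NC(=O)[C@H]1[C@@H]([C@H](O)CNC(=O)OC(C)(C)C)[C@H]([C@H](O)CNC(=O)OC(C)(C)C)[C@@H]1C(N)=O | intermediate
7 | (1R,2R,3R,4R)-1,2-bis(aminomethyl)-3,4-bis[(1S)-2-(Boc-amino)-1-hydroxyethyl]cyclobutane | NC[C@H]1[C@@H]([C@H](O)CNC(=O)OC(C)(C)C)[C@H]([C@H](O)CNC(=O)OC(C)(C)C)[C@@H]1CN | intermediate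
8 | 4-bromo-2-(trichloroacetyl)pyrrole | O=C(c1cc(Br)c[nH]1)C(Cl)(Cl)Cl | starting material
9 | mono-(4-bromopyrrole-2-carboxamide) of 7 | NC[C@H]1[C@@H]([C@H](O)CNC(=O)OC(C)(C)C)[C@H]([C@H](O)CNC(=O)OC(C)(C)C)[C@@H]1CNC(=O)c1cc(Br)c[nH]1 | intermediate
10 | 2-(trichloroacetyl)pyrrole | O=C(c1ccc[nH]1)C(Cl)(Cl)Cl | starting material
11 | mixed pyrrole/4-bromopyrrole bis-amide diol | O=C(NC[C@H]1[C@@H]([C@H](O)CNC(=O)OC(C)(C)C)[C@H]([C@H](O)CNC(=O)OC(C)(C)C)[C@@H]1CNC(=O)c1cc(Br)c[nH]1)c1ccc[nH]1 | intermediate
12 | bis(α-Boc-aminoketone), acyl groups cis to adjacent CH2N arms (1R,2R,3R,4R) | O=C(NC[C@H]1[C@@H](C(=O)CNC(=O)OC(C)(C)C)[C@H](C(=O)CNC(=O)OC(C)(C)C)[C@@H]1CNC(=O)c1cc(Br)c[nH]1)c1ccc[nH]1 | intermediate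
13 | all-trans bis(α-Boc-aminoketone) (1S,2R,3R,4S) | O=C(NC[C@H]1[C@H](C(=O)CNC(=O)OC(C)(C)C)[C@@H](C(=O)CNC(=O)OC(C)(C)C)[C@@H]1CNC(=O)c1cc(Br)c[nH]1)c1ccc[nH]1 | intermediate
14 | cyanamide | N#CN | starting material
15 | desbromosceptrin | Nc1ncc([C@H]2[C@H](CNC(=O)c3ccc[nH]3)[C@@H](CNC(=O)c3cc(Br)c[nH]3)[C@@H]2c2cnc(N)[nH]2)[nH]1 | target

## Step count and risks

Total steps: 9. Longest linear sequence: 9 (from 1; all other inputs are purchased).

Steps most likely to fail:

1. **Step 2 (photodimerisation).** Head-to-tail and syn-facial dimers will compete, facial selectivity of 5-substituted butenolides is moderate, and intermolecular efficiency may be low. Fallback: form the cyclobutane through the other pair of bonds, by sensitised [2+2] of maleic anhydride with the D-mannitol-derived (E)-1,2-bis(2,2-dimethyl-1,3-dioxolan-4-yl)ethene. The dioxolane carbinol centres take the role of C5 (later oxidised to the ketones) and the anhydride is converted via the trans-diester into the CH2N arms, at a cost of about four extra steps.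

2. **Step 4 (borane reduction of the bis-hydroxyamide).** Risks are relactonisation with loss of NH3, partial carbamate reduction, and stubborn amine–boranes. Fallback: avoid amide reduction by dehydrating the primary amides to the bis-nitrile (TFAA/pyridine, carbinols transiently acylated) and reducing the nitriles with NaBH4/CoCl2.

3. **Step 8 (double epimerisation).** The cis-diacyl mono-epimer is a 1,4-diketone that could undergo aldol chemistry, and equilibration may be incomplete. Fallback: invert the other pair of centres instead. Start from ent-1, methanolyse ent-4 to the O-silylated bis-ester, and epimerise the ester-bearing carbons with NaOMe before amide formation and reduction, so the ketone-bearing carbons already have the required configuration and never need inversion.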